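A direct plan would N-alkylate a silylated pyroglutaminol to lactam A1 and add its enolate to silyl butenolide A2, with methylation of the new enolate.
It would then excise the oxygenated butenolide carbon to free a C11 aldehyde, extend this by a Z-selective Wittig reaction and build lactone E late on the C3 arm.
It would close the 11-membered ring last, by intramolecular nitrile oxide cycloaddition of oxime A3 to isoxazoline A4, then N–O hydrogenolysis and lactonisation.
Weak step (a): the macrocyclic nitrile oxide cycloaddition would close an 11-membered ring against strain and entropy at high dilution, with its regiochemistry and both new centres (C10, C11) resting on one conformational preference.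
Weak step (b): the excision of the relay centre (silylation, desilylation, saponification, glycol cleavage, olefination, esterification, alcohol oxidation) would spend seven operations of protection and redox to build one C=C bond.
Weak step (c): the late acid chloride acylation and ketone reduction would set C18 on a fully elaborated intermediate and put the N-bearing C3 centre at risk.

**Retrosynthetic overview**
The C9 ketone and the C9a lactam carbonyl are read as the two ends of a cut C9=C9a enamine bond, so the 11-membered ring is the periphery of a fused seven-membered ring B (N4, C5–C9, C9a) and six-membered ring C (C9a, C9, C10, C11, C12, C1).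
Ring order: lactone E (Fukuyama coupling, Felkin reduction), then C1–C12 and the C13 methyl (Michael addition/methylation on a 5-silyloxy δ-lactone, which δ→γ translactonisation turns into cis lactone D), then ring C (aldol condensation), then rings A and B (imine condensation, N-alkylation).
Ethyl cuprate addition at C10 of ene-iminium 26 then makes the C9=C9a enamine as a single regioisomer, and O2 cuts that bond (7 + 6 → 11 ring expansion).
No ring larger than seven is closed, C10 is set anti to the cis-fused lactone, the acceptor's C–O centre is kept as C11 instead of being excised, and lactone E is made first on a small fragment.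

Key step: step 13

Remark: locants follow the tuberostemonine convention (ring A = N4, C3, C2, C1, C9a; C5–C8 tetramethylene; C9 ketone; C10 ethyl-bearing; C11–C14 lactone D; C18–C21 lactone E). It is assumed that the tetrasubstituted C9=C9a enamine does not tautomerise toward C1 under the aprotic, base-free conditions of step 13.

Step 1
Reactants: 1 (S)-1-(tert-butoxycarbonyl)-5-oxopyrrolidine-2-carboxylic acid
Product: 2 S-ethyl (S)-1-(tert-butoxycarbonyl)-5-oxopyrrolidine-2-carbothioate
Conditions: EtSH, DCC, DMAP (cat.), CH2Cl2, 0 °C → rt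
Reagents that add atoms: ethanethiol, CCS
Why: Steglich thioesterification activates the acid for a neutral ketone synthesis, and the C3 centre is safe because its doubly acylated nitrogen cannot form an azlactone.

Step 2
Reactants: 2 S-ethyl (S)-1-(tert-butoxycarbonyl)-5-oxopyrrolidine-2-carbothioate; 3 methyl (R)-3-bromo-2-methylpropanoate
Product: 5 tert-butyl (S)-2-[(S)-4-methoxy-3-methyl-4-oxobutanoyl]-5-oxopyrrolidine-1-carboxylate, via zinc homoenolate 4 (not isolated)
Conditions: 3, Zn dust, LiCl, THF, 40 °C; then 2, PdCl2(PPh3)2 (5 mol %), PhMe/THF, rt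
Reagents that add atoms: none
Why: Fukuyama coupling of the thioester with the configurationally stable β-zinc ester gives the γ-keto ester under neutral conditions that spare the N-Boc lactam, and C20 is bought in with 3.

Step 3
Reactants: 5 tert-butyl (S)-2-[(S)-4-methoxy-3-methyl-4-oxobutanoyl]-5-oxopyrrolidine-1-carboxylate
Product: 7 tert-butyl (S)-2-[(2S,4S)-4-methyl-5-oxooxolan-2-yl]-5-oxopyrrolidine-1-carboxylate, via hydroxy ester 6 (not isolated)
Conditions: LiBH(s-Bu)3, THF, −78 °C; AcOH, −78 °C; then PPTS (cat.), PhMe, 60 °C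
Reagents that add atoms: none
Why: The bulky borohydride reduces only the ketone under polar Felkin–Anh control (imide nitrogen anti to the hydride) to set 18S, and acid-catalysed lactonisation of the γ-hydroxy ester closes lactone E.

Step 4
Reactants: 8 (R)-but-3-ene-1,2-diol; 9 prop-2-enoyl chloride
Product: 10 (R)-2-hydroxybut-3-en-1-yl prop-2-enoate
Conditions: 2,4,6-collidine, CH2Cl2, −78 °C
Reagents that add atoms: none
Why: Acylation at low temperature with a hindered base selects the primary hydroxyl and leaves the stereocentre untouched.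

Step 5
Reactants: 10 (R)-2-hydroxybut-3-en-1-yl prop-2-enoate
Product: 11 (R)-2-[(tert-butyldimethylsilyl)oxy]but-3-en-1-yl prop-2-enoate
Conditions: TBSOTf, 2,6-lutidine, CH2Cl2, −78 → 0 °C
Reagents that add atoms: tert-butyldimethylsilyl trifluoromethanesulfonate, CC(C)(C)[Si](C)(C)OS(=O)(=O)C(F)(F)F
Why: Silylation of the allylic alcohol installs the bulky, non-acylating group that will direct the Michael addition.

Step 6
Reactants: 11 (R)-2-[(tert-butyldimethylsilyl)oxy]but-3-en-1-yl prop-2-enoate
Product: 12 (R)-5-[(tert-butyldimethylsilyl)oxy]-5,6-dihydro-2H-pyran-2-one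
Conditions: second-generation Grubbs catalyst (3 mol %), CH2Cl2, 40 °C
Reagents that add atoms: none
Why: Ring-closing metathesis of the acrylate with the terminal alkene gives the six-membered unsaturated lactone and is driven by loss of ethene.

Step 7
Reactants: 7 tert-butyl (S)-2-[(2S,4S)-4-methyl-5-oxooxolan-2-yl]-5-oxopyrrolidine-1-carboxylate; 12 (R)-5-[(tert-butyldimethylsilyl)oxy]-5,6-dihydro-2H-pyran-2-one
Product: 15 tert-butyl (3S,5S)-3-[(3S,4S,5R)-5-[(tert-butyldimethylsilyl)oxy]-3-methyl-2-oxooxan-4-yl]-5-[(2S,4S)-4-methyl-5-oxooxolan-2-yl]-2-oxopyrrolidine-1-carboxylate, via lithium lactam enolate 13 (not isolated), via lithium lactone enolate 14 (not isolated)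
Conditions: LiN(SiMe3)2, THF, −78 °C; 12, −78 °C; then MeI, DMPU, −78 → −40 °C
Reagents that add atoms: iodomethane, CI
Why: In this tandem Michael addition/enolate alkylation the imide-like lactam enolate attacks C12 anti to the C11 silyloxy group from its face anti to the C3 substituent (sets C12 and C1), and the δ-lactone enolate is methylated anti to the new C12 substituent (sets C13).

Step 8
Reactants: 15 (the N-Boc lactam above)
Product: 16 S-ethyl (2S,4S)-4-[(tert-butoxycarbonyl)amino]-2-[(3S,4R,5R)-5-[(tert-butyldimethylsilyl)oxy]-3-methyl-2-oxooxan-4-yl]-4-[(2S,4S)-4-methyl-5-oxooxolan-2-yl]butanethioate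
Conditions: EtSLi (from EtSH and n-BuLi), THF, −78 → 0 °C; aq. NH4Cl
Reagents that add atoms: ethanethiol, CCS
Why: Thiolysis of the activated N-acyl carbamate opens ring A irreversibly to the thioester, whereas thiolate attack on either lactone is reversible and C1 is not enolised by this weak base.

Step 9
Reactants: 16 (the thioester above); 17 1-chloro-5-iodopentane
Product: 19 tert-butyl N-[(1S,3S)-9-chloro-3-[(3S,4S,5R)-5-[(tert-butyldimethylsilyl)oxy]-3-methyl-2-oxooxan-4-yl]-1-[(2S,4S)-4-methyl-5-oxooxolan-2-yl]-4-oxononyl]carbamate, via alkylzinc iodide 18 (not isolated)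
Conditions: 17, Zn dust, LiCl, THF, 40 °C; then 16, PdCl2(PPh3)2 (5 mol %), PhMe/THF, rt
Reagents that add atoms: none
Why: A second Fukuyama coupling turns C9a into a ketone carrying C9–C5 with its terminal chloride, chemoselectively beside two lactones and the carbamate and without epimerising C1.

Step 10
Reactants: 19 (the silyloxy δ-lactone ketone above)
Product: 21 tert-butyl N-[(1S,3S)-9-chloro-3-[(2R,3S,4S)-2-(hydroxymethyl)-4-methyl-5-oxooxolan-3-yl]-1-[(2S,4S)-4-methyl-5-oxooxolan-2-yl]-4-oxononyl]carbamate, via hydroxy δ-lactone 20 (not isolated)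
Conditions: HF·pyridine, THF, 0 °C → rt; then CSA (cat.), CH2Cl2, rt
Reagents that add atoms: none
Why: Desilylation frees the C11 hydroxyl, and acid-catalysed translactonisation moves the acyl group to it to give the favoured five-membered lactone D; because no bond to C11 or C12 breaks, the 4,5-trans δ-lactone becomes the γ-lactone with C10 and C1 cis.

Step 11
Reactants: 21 (the hydroxymethyl lactone above)
Product: 23 tert-butyl N-[(1S)-2-[(3S,3aS,4S,7aR)-6-(4-chlorobutyl)-3-methyl-2,5-dioxo-2,3,3a,4,5,7a-hexahydro-1-benzofuran-4-yl]-1-[(2S,4S)-4-methyl-5-oxooxolan-2-yl]ethyl]carbamate, via keto aldehyde 22 (not isolated)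
Conditions: Dess–Martin periodinane, NaHCO3, CH2Cl2, 0 °C → rt; filter; then Bn2NH·CF3CO2H (0.3 equiv), PhH, 50 °C
Reagents that add atoms: none
Why: Oxidation gives a 1,5-keto aldehyde whose amine-salt-catalysed intramolecular aldol condensation (Robinson-type closure) can only join C9 to C10 through a six-membered transition state, closing ring C as the cis-fused enone, the more stable ring fusion to which C11 (γ to the enone) can equilibrate.

Step 12
Reactants: 23 (the bicyclic enone above)
Product: 26 tetracyclic ene-iminium iodide [N4=C9a iminium conjugated with C9=C10; rings A/B/C and lactone D closed; lactone E on C3; (1S,3S,11R,12S,13S,18S,20S)], via ammonium trifluoroacetate 24 (not isolated), via conjugated imine 25 (not isolated)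
Conditions: CF3CO2H, CH2Cl2, 0 °C; evaporate; NaHCO3, 4 Å MS, MeCN, rt; then NaI, 60 °C
Reagents that add atoms: sodium iodide, [Na+].[I-]
Why: Boc acidolysis frees the amine, which condenses with the enone carbonyl to the five-membered cyclic imine (ring A), and Finkelstein-assisted intramolecular Menshutkin N-alkylation (7-exo-tet) closes ring B and quaternises nitrogen, with no added base to enolise C1.

Step 13
Reactants: 26 (the ene-iminium iodide above)
Product: 29 tuberostemonone (1S,3S,10S,11R,12S,13S,18S,20S; the target), via enamine 27 (not isolated), via dioxetane 28 (not isolated)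
Conditions: Et2CuLi (from EtLi and CuI), Et2O/THF, −78 °C; filtration through basic alumina under Ar; then O2, tetraphenylporphyrin (cat.), visible light, CH2Cl2, −78 °C → rt
Reagents that add atoms: lithium diethylcuprate, CC[Cu-]CC.[Li+]; dioxygen, O=O
Why: Proposed new method: the Gilman reagent should transfer ethyl 1,4 to the ene-iminium (π-complexation at C9=C10, C–C bond formation at C10, the tetrasubstituted iminium carbon C9a being too hindered for 1,2-attack), which is the iminium counterpart of cuprate addition to a 2-substituted cyclohexenone and gives the tetrasubstituted C9=C9a enamine 27 as the only regioisomer because no proton source can relay the double bond toward C1. Singlet oxygen then adds [2+2] across this electron-rich bond to dioxetane 28, whose cycloreversion gives the C9 ketone and the C9a lactam, the known photooxygenative cleavage of enamines. The step closes no ring: the 11-membered ring appears by scission of the bond shared by rings B and C, a 7 + 6 → 11 ring expansion that pays no macrocyclisation entropy. C10 is the only new stereocentre and is set by attack on the convex face, anti to cis-fused lactone D, whose C11–O bond lies pseudo-equatorial (ring A holds C2 in the iminium plane) and is therefore not aligned for allylic ionisation. The step needs 1,4- over 1,2-selectivity and an enamine that survives until oxygenation, secured by the hindered ketiminium carbon and by proton-free handling at −78 °C. C1, C11, C12 and C13 are untouched and the base-sensitive β-acyloxy ketone is released under neutral conditions.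

**Compound list**
1 | (S)-1-(tert-butoxycarbonyl)-5-oxopyrrolidine-2-carboxylic acid (Boc-L-pyroglutamic acid) | CC(C)(C)OC(=O)N1C(=O)CC[C@H]1C(=O)O | starting material
2 | S-ethyl (S)-1-(tert-butoxycarbonyl)-5-oxopyrrolidine-2-carbothioate | CC(C)(C)OC(=O)N1C(=O)CC[C@H]1C(=O)SCC | intermediate
3 | methyl (R)-3-bromo-2-methylpropanoate | BrC[C@H](C)C(=O)OC | starting material
4 | (R)-(3-methoxy-2-methyl-3-oxopropyl)zinc bromide | Br[Zn]C[C@H](C)C(=O)OC | intermediate (not isolated)
5 | tert-butyl (S)-2-[(S)-4-methoxy-3-methyl-4-oxobutanoyl]-5-oxopyrrolidine-1-carboxylate | CC(C)(C)OC(=O)N1C(=O)CC[C@H]1C(=O)C[C@H](C)C(=O)OC | intermediate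
6 | tert-butyl (S)-2-[(1S,3S)-1-hydroxy-4-methoxy-3-methyl-4-oxobutyl]-5-oxopyrrolidine-1-carboxylate | CC(C)(C)OC(=O)N1C(=O)CC[C@H]1[C@@H](O)C[C@H](C)C(=O)OC | intermediate (not isolated)
7 | tert-butyl (S)-2-[(2S,4S)-4-methyl-5-oxooxolan-2-yl]-5-oxopyrrolidine-1-carboxylate | CC(C)(C)OC(=O)N1C(=O)CC[C@H]1[C@@H]2C[C@H](C)C(=O)O2 | intermediate
8 | (R)-but-3-ene-1,2-diol | OC[C@H](O)C=C | starting material
9 | prop-2-enoyl chloride (acryloyl chloride) | C=CC(=O)Cl | starting material
10 | (R)-2-hydroxybut-3-en-1-yl prop-2-enoate | C=CC(=O)OC[C@H](O)C=C | intermediate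
11 | (R)-2-[(tert-butyldimethylsilyl)oxy]but-3-en-1-yl prop-2-enoate | C=CC(=O)OC[C@H](O[Si](C)(C)C(C)(C)C)C=C | intermediate
12 | (R)-5-[(tert-butyldimethylsilyl)oxy]-5,6-dihydro-2H-pyran-2-one | O=C1C=C[C@@H](O[Si](C)(C)C(C)(C)C)CO1 | intermediate
13 | lithium enolate of lactam 7 | CC(C)(C)OC(=O)N1C(O[Li])=CC[C@H]1[C@@H]2C[C@H](C)C(=O)O2 | intermediate (not isolated)
14 | lithium δ-lactone enolate of the Michael adduct (des-methyl 15) | CC(C)(C)OC(=O)N1C(=O)[C@@H](C[C@H]1[C@@H]2C[C@H](C)C(=O)O2)[C@@H]3[C@@H](O[Si](C)(C)C(C)(C)C)COC(O[Li])=C3 | intermediate (not isolated)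
15 | tert-butyl (3S,5S)-3-[(3S,4S,5R)-5-[(tert-butyldimethylsilyl)oxy]-3-methyl-2-oxooxan-4-yl]-5-[(2S,4S)-4-methyl-5-oxooxolan-2-yl]-2-oxopyrrolidine-1-carboxylate | CC(C)(C)OC(=O)N1C(=O)[C@@H](C[C@H]1[C@@H]2C[C@H](C)C(=O)O2)[C@@H]3[C@@H](O[Si](C)(C)C(C)(C)C)COC(=O)[C@H]3C | intermediate
16 | S-ethyl (2S,4S)-4-[(tert-butoxycarbonyl)amino]-2-[(3S,4R,5R)-5-[(tert-butyldimethylsilyl)oxy]-3-methyl-2-oxooxan-4-yl]-4-[(2S,4S)-4-methyl-5-oxooxolan-2-yl]butanethioate | CCSC(=O)[C@@H](C[C@H](NC(=O)OC(C)(C)C)[C@@H]2C[C@H](C)C(=O)O2)[C@@H]3[C@@H](O[Si](C)(C)C(C)(C)C)COC(=O)[C@H]3C | intermediate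
17 | 1-chloro-5-iodopentane | ClCCCCCI | starting material
18 | (5-chloropentyl)zinc iodide | ClCCCCC[Zn]I | intermediate (not isolated)
19 | tert-butyl N-[(1S,3S)-9-chloro-3-[(3S,4S,5R)-5-[(tert-butyldimethylsilyl)oxy]-3-methyl-2-oxooxan-4-yl]-1-[(2S,4S)-4-methyl-5-oxooxolan-2-yl]-4-oxononyl]carbamate | ClCCCCCC(=O)[C@@H](C[C@H](NC(=O)OC(C)(C)C)[C@@H]2C[C@H](C)C(=O)O2)[C@@H]3[C@@H](O[Si](C)(C)C(C)(C)C)COC(=O)[C@H]3C | intermediate
20 | tert-butyl N-[(1S,3S)-9-chloro-3-[(3S,4S,5R)-5-hydroxy-3-methyl-2-oxooxan-4-yl]-1-[(2S,4S)-4-methyl-5-oxooxolan-2-yl]-4-oxononyl]carbamate | ClCCCCCC(=O)[C@@H](C[C@H](NC(=O)OC(C)(C)C)[C@@H]2C[C@H](C)C(=O)O2)[C@@H]3[C@@H](O)COC(=O)[C@H]3C | intermediate (not isolated)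
21 | tert-butyl N-[(1S,3S)-9-chloro-3-[(2R,3S,4S)-2-(hydroxymethyl)-4-methyl-5-oxooxolan-3-yl]-1-[(2S,4S)-4-methyl-5-oxooxolan-2-yl]-4-oxononyl]carbamate | ClCCCCCC(=O)[C@@H](C[C@H](NC(=O)OC(C)(C)C)[C@@H]2C[C@H](C)C(=O)O2)[C@@H]3[C@H](CO)OC(=O)[C@H]3C | intermediate
22 | tert-butyl N-[(1S,3S)-9-chloro-3-[(2R,3S,4S)-2-formyl-4-methyl-5-oxooxolan-3-yl]-1-[(2S,4S)-4-methyl-5-oxooxolan-2-yl]-4-oxononyl]carbamate | ClCCCCCC(=O)[C@@H](C[C@H](NC(=O)OC(C)(C)C)[C@@H]2C[C@H](C)C(=O)O2)[C@@H]3[C@H](C=O)OC(=O)[C@H]3C | intermediate (not isolated)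
23 | tert-butyl N-[(1S)-2-[(3S,3aS,4S,7aR)-6-(4-chlorobutyl)-3-methyl-2,5-dioxo-2,3,3a,4,5,7a-hexahydro-1-benzofuran-4-yl]-1-[(2S,4S)-4-methyl-5-oxooxolan-2-yl]ethyl]carbamate | C1=C(CCCCCl)C(=O)[C@@H](C[C@H](NC(=O)OC(C)(C)C)[C@@H]3C[C@H](C)C(=O)O3)[C@@H]2[C@H]1OC(=O)[C@H]2C | intermediate
24 | ammonium trifluoroacetate of des-Boc 23 | C1=C(CCCCCl)C(=O)[C@@H](C[C@H]([NH3+])[C@@H]3C[C@H](C)C(=O)O3)[C@@H]2[C@H]1OC(=O)[C@H]2C.[O-]C(=O)C(F)(F)F | intermediate (not isolated)
25 | tricyclic conjugated imine (N4=C9a, C9=C10; rings A and C and lactone D closed; 4-chlorobutyl on C9; 1S,3S,11R,12S,13S,18S,20S) | C1=C(CCCCCl)C5=N[C@H]([C@@H]4C[C@H](C)C(=O)O4)C[C@H]5[C@@H]2[C@H]1OC(=O)[C@H]2C | intermediate (not isolated)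
26 | tetracyclic ene-iminium iodide (N4=C9a iminium conjugated with C9=C10; rings A, B, C and lactone D closed; 1S,3S,11R,12S,13S,18S,20S) | C1=C6CCCC[N+]5=C6[C@@H](C[C@H]5[C@@H]4C[C@H](C)C(=O)O4)[C@@H]2[C@H]1OC(=O)[C@H]2C.[I-] | intermediate
27 | tetracyclic C9=C9a enamine with ethyl on C10 (1S,3S,10R,11R,12S,13S,18S,20S) | CC[C@@H]1C6=C7N(CCCC6)[C@H]([C@@H]4C[C@H](C)C(=O)O4)C[C@H]7[C@@H]2[C@H]1OC(=O)[C@H]2C | intermediate (not isolated)
28 | 1,2-dioxetane across C9–C9a of 27 (new centres at C9 and C9a undefined and transient) | CC[C@@H]1C6(OO5)C57N(CCCC6)[C@H]([C@@H]4C[C@H](C)C(=O)O4)C[C@H]7[C@@H]2[C@H]1OC(=O)[C@H]2C | intermediate (not isolated)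
29 | tuberostemonone (1S,3S,10S,11R,12S,13S,18S,20S) | CC[C@@H]1C(=O)CCCCN2C(=O)[C@@H](C[C@H]2[C@@H]2C[C@H](C)C(=O)O2)[C@@H]2[C@H]1OC(=O)[C@H]2C | target

**Step count:** 13 steps in total; the longest linear sequence is 10 steps (steps 1, 2, 3, 7, 8, 9, 10, 11, 12, 13 from 1; the acceptor branch, steps 4–6, is equally long to 29).

**Steps most likely to fail**

Step 13 (Proposed new method). The cuprate may attack the iminium carbon, deprotonate C1 or C11 instead of adding, or ionise the allylic lactone oxygen, and the enamine may tautomerise toward C1 before it is oxygenated. The fallback sets out from enone 23, uses known chemistry and installs the ethyl group and the C9 oxygen at the ketone stage. Conjugate addition of Et2CuLi with Me3SiCl trapping would give the regiodefined trimethylsilyl enol ether F1. Rubottom oxidation (m-CPBA, then dilute acid) would give the C9-hydroxy ketone F2. Boc removal, imine condensation and NaI-assisted N-alkylation as in step 12 would then give the α-hydroxy iminium iodide F3. Glycol-type cleavage of its water adduct (NaIO4, aqueous MeCN, pH 7 buffer) would break the C9–C9a bond and rejoin the route at 29.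

Step 12. The seven-membered N-alkylation is slow, and during it the basic imine may relay protons, so that C1 is eroded by imine–enamine tautomerism. The fallback sets out from 26 obtained as a C1 mixture and sets that centre after ring closure instead of carrying it through. KN(SiMe3)2 at −78 °C would give the cross-conjugated tetracyclic 2-aminodiene F4. Kinetic C-protonation with 2,4,6-trimethylpyridinium iodide at −78 °C, on the convex face anti to the C12–C13 bond of lactone D, would return to 26 as one C1 epimer.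

Step 11. The α-acyloxy aldehyde may epimerise or decompose under amine-salt catalysis before C9 closes onto it, or the ketone may enolise toward C1. The fallback sets out from 21. It would be oxidised to 22 as before, but the carbamate would be cleaved first (CF3CO2H), so that the freed amine closes ring A to the 2-alkyl-1-pyrroline aldehyde F5. The exocyclic enamine tautomer of F5 would then condense with the C10 aldehyde (AcOH, PhMe, 40 °C) in an intramolecular imine–aldehyde aldol condensation. This rejoins the route at conjugated imine 25.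

**Further compounds**
F1 | step 13 | trimethylsilyl enol ether of the C10-ethyl ketone from 23 (C9a–OSiMe3, C9=C9a) | CC[C@@H]1C(CCCCCl)=C(O[Si](C)(C)C)[C@@H](C[C@H](NC(=O)OC(C)(C)C)[C@@H]3C[C@H](C)C(=O)O3)[C@@H]2[C@H]1OC(=O)[C@H]2C
F2 | step 13 | C9-hydroxy C9a-ketone (C10 ethyl; C9 configuration immaterial) | CC[C@@H]1C(O)(CCCCCl)C(=O)[C@@H](C[C@H](NC(=O)OC(C)(C)C)[C@@H]3C[C@H](C)C(=O)O3)[C@@H]2[C@H]1OC(=O)[C@H]2C
F3 | step 13 | tetracyclic C9-hydroxy iminium iodide (N4=C9a) | CC[C@@H]1C6(O)CCCC[N+]5=C6[C@@H](C[C@H]5[C@@H]4C[C@H](C)C(=O)O4)[C@@H]2[C@H]1OC(=O)[C@H]2C.[I-]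
F4 | step 12 | tetracyclic cross-conjugated 2-aminodiene (C1=C9a, C9=C10) | C1=C6CCCCN5C6=C(C[C@H]5[C@@H]4C[C@H](C)C(=O)O4)[C@@H]2[C@H]1OC(=O)[C@H]2C
F5 | step 11 | 2-(5-chloropentyl)-1-pyrroline carrying the formyl lactone D on C1 and lactone E on C3 | ClCCCCCC5=N[C@H]([C@@H]4C[C@H](C)C(=O)O4)C[C@H]5[C@@H]3[C@H](C=O)OC(=O)[C@H]3C
A1 | direct plan | (S)-5-[(tert-butyldimethylsilyloxy)methyl]-1-[4-(1,3-dioxolan-2-yl)butyl]pyrrolidin-2-one | O=C1CC[C@@H](CO[Si](C)(C)C(C)(C)C)N1CCCCC2OCCO2
A2 | direct plan | (S)-5-[(tert-butyldimethylsilyloxy)methyl]furan-2(5H)-one | O=C1C=C[C@@H](CO[Si](C)(C)C(C)(C)C)O1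
A3 | direct plan | methyl (2S,3S,4Z)-3-{(3S,5S)-1-[5-(hydroxyimino)pentyl]-5-[(2S,4S)-4-methyl-5-oxooxolan-2-yl]-2-oxopyrrolidin-3-yl}-2-methylhept-4-enoate | ON=CCCCCN1C(=O)[C@@H](C[C@H]1[C@@H]1C[C@H](C)C(=O)O1)[C@H](/C=C\CC)[C@H](C)C(=O)OC
A4 | direct plan | macrocyclic 2-isoxazoline (C9=N–O–C11) with the methyl ester side chain on C12 | CC[C@@H]1C(=NO2)CCCCN3C(=O)[C@@H](C[C@H]3[C@@H]3C[C@H](C)C(=O)O3)[C@@H]([C@H](C)C(=O)OC)[C@H]12
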